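**Retrosynthetic overview**
1. Target 25 ⇐ aryl bromide 22 + (E)-alkenyl boronate 23 (Suzuki–Miyaura, then acetal hydrolysis); the enal goes on last because every earlier stage uses hydride.
2. Each erythro aryl-glycerol aryl ether ⇐ phenol + bromoacetyl oxazolidinone 13 (C–O bond), Mg-catalysed anti-aldol with an aryl aldehyde (C7–C8 bond), LiBH4; run twice (ring B with aldehyde 4, ring A with vanillin acetate 19).
3. Phenol 10 (rings C and D) ⇐ key disconnection of the C3–C3a (8–5') bond: oxidative ring contraction of (R)-flavanone 7. The ketone α-carbon is made electrophilic as an α-(aryl-λ3-iodanyl) ketal (an enolonium equivalent) and captures the electron-rich ring-D carbon by a 1,2-shift.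
4. (R)-7 ⇐ kinetic resolution of racemic flavanone 6 ⇐ acetophenone 2 + aldehyde 4 (Claisen–Schmidt, then oxa-Michael).
5. Ring order: pyranone ring (step 3), then its contraction to the dihydrofuran ring (step 5); no other ring is built.

Assumption: the target is taken exactly as written, which I read as 7R,8S (erythro, anti) in both aryl-glycerol units and 2R,3S (trans) in the dihydrobenzofuran; rings are lettered A (guaiacyl), B and C (syringyl), D (benzofuran arene).
Abbreviations: Q = (2R,3S)-5-bromo-3-(hydroxymethyl)-7-methoxy-2,3-dihydro-1-benzofuran-2-yl; TMS = trimethylsilyl.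

**Step 1**
Reactants: 1 1-(2-hydroxy-3-methoxyphenyl)ethan-1-one
Product: 2 1-(5-bromo-2-hydroxy-3-methoxyphenyl)ethan-1-one
Conditions: NBS (1.05 equiv), MeCN, 0 °C → rt
Reagents that add atoms: N-bromosuccinimide, O=C1CCC(=O)N1Br
Why: Electrophilic aromatic bromination; the phenolic OH directs para (C5), its ortho positions being blocked by acetyl and OMe.

**Step 2**
Reactants: 3 syringaldehyde (4-hydroxy-3,5-dimethoxybenzaldehyde)
Product: 4 4-formyl-2,6-dimethoxyphenyl pivalate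
Conditions: PivCl (1.2 equiv), Et3N (1.5 equiv), DMAP (5 mol %), CH2Cl2, 0 °C → rt
Reagents that add atoms: pivaloyl chloride, CC(C)(C)C(Cl)=O
Why: DMAP-catalysed O-acylation; the pivalate shields the phenol from the later iodine oxidant, lowers the migratory aptitude of ring C, and is removed by hydride.

**Step 3**
Reactants: 2 1-(5-bromo-2-hydroxy-3-methoxyphenyl)ethan-1-one; 4 4-formyl-2,6-dimethoxyphenyl pivalate
Product: 6 racemic 4-(6-bromo-8-methoxy-4-oxochroman-2-yl)-2,6-dimethoxyphenyl pivalate, via 2'-hydroxychalcone 5 (not isolated)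
Conditions: L-proline (0.3 equiv), DMF, 80 °C, 24 h (residual 5 recycled)
Reagents that add atoms: none
Why: Amine-catalysed Claisen–Schmidt condensation followed by intramolecular oxa-Michael addition of the ortho-phenol (one-pot flavanone synthesis), mild enough to keep the hindered aryl pivalate; C2 is formed racemic.

**Step 4**
Reactants: 6 racemic flavanone
Product: 7 4-[(2R)-6-bromo-8-methoxy-4-oxochroman-2-yl]-2,6-dimethoxyphenyl pivalate
Conditions: RuCl(p-cymene)[(S,S)-TsDPEN] (1 mol %), HCO2H/Et3N (5:2), EtOAc, rt, stopped at about 55% conversion; chromatography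
Reagents that add atoms: none
Why: Noyori–Ikariya asymmetric transfer hydrogenation run as a kinetic resolution: the (S,S)-catalyst makes 4S carbinols and reduces only the (2S)-enantiomer quickly (to the cis-flavanol), so (2R)-7 is recovered in high ee (at most 50% yield), which fixes the future C2 of the dihydrobenzofuran.

**Step 5 (key step)**
Reactants: 7 (2R)-flavanone
Product: 9 methyl (2R,3R)-5-bromo-2-[3,5-dimethoxy-4-(pivaloyloxy)phenyl]-7-methoxy-2,3-dihydro-1-benzofuran-3-carboxylate, via enol ether 8 (not isolated)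
Conditions: PhI(OAc)2 (1.3 equiv), conc. H2SO4 (1.5 equiv), HC(OMe)3, rt, 4 h; aq NaHCO3
Reagents that add atoms: trimethyl orthoformate, COC(OC)OC; water, O
Why: Hypervalent-iodine oxidative ring contraction of a flavanone (1,2-aryl shift, semipinacol type): the ketone becomes enol ether 8, the trivalent iodine reagent puts a phenyl-λ3-iodanyl group on C3 trans to the 2-aryl group and so turns this normally nucleophilic α-carbon into an enolonium equivalent, and the electron-rich ring-D carbon C4a (also normally a nucleophilic carbon), anti-periplanar to the C3–I bond, migrates to C3 with inversion as PhI leaves, so the 8–5' C–C bond, the five-membered ring and the 2,3-trans relation form together while C2 is untouched.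

**Step 6**
Reactants: 9 ring-contracted methyl ester
Product: 10 4-Q-2,6-dimethoxyphenol, i.e. 4-[(2R,3S)-5-bromo-3-(hydroxymethyl)-7-methoxy-2,3-dihydro-1-benzofuran-2-yl]-2,6-dimethoxyphenol
Conditions: LiAlH4 (3 equiv), THF, 0 °C, 1 h; Rochelle salt work-up
Reagents that add atoms: none
Why: Hydride reduction of the methyl ester to CH2OH and reductive cleavage of the aryl pivalate in one operation; the trans arrangement is the thermodynamic one and is kept (C3 becomes S only through the priority change).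

**Step 7**
Reactants: 11 (S)-4-benzyl-1,3-oxazolidin-2-one; 12 bromoacetyl bromide
Product: 13 (4S)-4-benzyl-3-(bromoacetyl)-1,3-oxazolidin-2-one
Conditions: n-BuLi (1.0 equiv), THF, −78 °C; then 12 (1.1 equiv), −78 → 0 °C
Reagents that add atoms: none
Why: N-acylation of the lithiated Evans oxazolidinone with the more reactive acyl bromide end of 12.

**Step 8**
Reactants: 10 4-Q-2,6-dimethoxyphenol; 13 bromoacetyl oxazolidinone
Product: 14 (4S)-4-benzyl-3-[(4-Q-2,6-dimethoxyphenoxy)acetyl]-1,3-oxazolidin-2-one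
Conditions: K2CO3 (1.5 equiv), acetone, rt, 12 h
Reagents that add atoms: none
Why: Williamson ether synthesis (SN2 at the α-bromo imide); K2CO3 deprotonates only the phenol, so the primary alcohol is not alkylated.

**Step 9**
Reactants: 14 aryloxyacetyl imide; 4 4-formyl-2,6-dimethoxyphenyl pivalate
Product: 16 (4S)-4-benzyl-3-[(2R,3R)-3-hydroxy-3-(3,5-dimethoxy-4-pivaloyloxyphenyl)-2-(4-Q-2,6-dimethoxyphenoxy)propanoyl]-1,3-oxazolidin-2-one, via bis-TMS ether 15 (not isolated)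
Conditions: MgCl2 (0.2 equiv), Et3N (4 equiv), TMSCl (3 equiv), 4 (1.3 equiv), EtOAc, rt, 24 h; then THF/1 M HCl (5:1), 0 °C, 30 min
Reagents that add atoms: none
Why: Evans magnesium-halide-catalysed direct anti-aldol (soft enolisation, silylative turnover), here extended from propionyl to an aryloxyacetyl imide: the chelated Z-enolate is attacked on the face away from the benzyl group (same sense as Evans alkylation) through a boat-like transition state, giving the (2R,3R)-anti adduct, which is the erythro 7R,8S unit of ring B; TMSCl also masks the free CH2OH in situ.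

**Step 10**
Reactants: 16 aldol adduct
Product: 17 (1R,2S)-1-(4-hydroxy-3,5-dimethoxyphenyl)-2-(4-Q-2,6-dimethoxyphenoxy)propane-1,3-diol
Conditions: LiBH4 (5 equiv), THF/MeOH (20:1), 0 °C → rt
Reagents that add atoms: none
Why: Reductive removal of the oxazolidinone auxiliary gives the 1,3-diol and the same hydride cleaves the aryl pivalate, freeing the ring-B phenol; no stereocentre is touched (C8 becomes S only by priority change).

**Step 11**
Reactants: 17 ring-B phenol triol; 13 bromoacetyl oxazolidinone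
Product: 18 (4S)-4-benzyl-3-[(4-{(1R,2S)-1,3-dihydroxy-2-(4-Q-2,6-dimethoxyphenoxy)propyl}-2,6-dimethoxyphenoxy)acetyl]-1,3-oxazolidin-2-one
Conditions: K2CO3 (1.5 equiv), acetone, 40 °C
Reagents that add atoms: none
Why: Williamson ether synthesis, chemoselective for the phenoxide over the three aliphatic hydroxyls.

**Step 12**
Reactants: 18 aryloxyacetyl imide; 19 vanillin acetate (4-formyl-2-methoxyphenyl acetate)
Product: 21 (4S)-4-benzyl-3-[(2R,3R)-3-(4-acetoxy-3-methoxyphenyl)-3-hydroxy-2-(4-{(1R,2S)-1,3-dihydroxy-2-(4-Q-2,6-dimethoxyphenoxy)propyl}-2,6-dimethoxyphenoxy)propanoyl]-1,3-oxazolidin-2-one, via tetrakis-TMS ether 20 (not isolated)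
Conditions: MgCl2 (0.3 equiv), Et3N (7 equiv), TMSCl (6 equiv), 19 (1.5 equiv), EtOAc, rt, 24 h; then THF/1 M HCl (5:1), 0 °C, 20 min
Reagents that add atoms: none
Why: Second Evans magnesium-halide-catalysed anti-aldol under the same auxiliary control, setting the (7R,8S) erythro unit of ring A; the three free hydroxyls are silylated in situ and released in the brief cold acid work-up.

**Step 13**
Reactants: 21 aldol adduct
Product: 22 (1R,2S)-1-(4-hydroxy-3-methoxyphenyl)-2-(4-{(1R,2S)-1,3-dihydroxy-2-(4-Q-2,6-dimethoxyphenoxy)propyl}-2,6-dimethoxyphenoxy)propane-1,3-diol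
Conditions: LiBH4 (5 equiv), THF/MeOH (20:1), 0 °C → rt
Reagents that add atoms: none
Why: Reductive removal of the auxiliary to the 1,3-diol with simultaneous cleavage of the aryl acetate, giving the free ring-A phenol without touching the aryl bromide or any stereocentre.

**Step 14**
Reactants: 22 aryl bromide; 23 (E)-2-(3,3-diethoxyprop-1-en-1-yl)-4,4,5,5-tetramethyl-1,3,2-dioxaborolane
Product: 25 CNP0192639.1, via diethyl acetal 24 (not isolated)
Conditions: 23 (1.5 equiv), Pd(OAc)2 (5 mol %), SPhos (10 mol %), K3PO4 (3 equiv), THF/H2O (4:1), 50 °C; then 0.5 M aq HCl, THF, 0 °C → rt, 20 min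
Reagents that add atoms: water, O
Why: Suzuki–Miyaura coupling of the aryl bromide with the (E)-alkenyl boronate (alkene geometry retained), then mild hydrolysis of the allylic acetal to the (E)-enal; free phenol and alcohols are tolerated and no stereocentre is at risk under these conditions.

**Compound list**
1 | 1-(2-hydroxy-3-methoxyphenyl)ethan-1-one | CC(=O)c1cccc(OC)c1O | starting material
2 | 1-(5-bromo-2-hydroxy-3-methoxyphenyl)ethan-1-one | CC(=O)c1cc(Br)cc(OC)c1O | intermediate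
3 | syringaldehyde | COc1cc(C=O)cc(OC)c1O | starting material
4 | 4-formyl-2,6-dimethoxyphenyl pivalate | COc1cc(C=O)cc(OC)c1OC(=O)C(C)(C)C | intermediate
5 | 4-[(E)-3-(5-bromo-2-hydroxy-3-methoxyphenyl)-3-oxoprop-1-en-1-yl]-2,6-dimethoxyphenyl pivalate | COc1cc(Br)cc(C(=O)/C=C/c2cc(OC)c(OC(=O)C(C)(C)C)c(OC)c2)c1O | intermediate (not isolated)
6 | racemic 4-(6-bromo-8-methoxy-4-oxochroman-2-yl)-2,6-dimethoxyphenyl pivalate | COc1cc(Br)cc2C(=O)CC(Oc12)c3cc(OC)c(OC(=O)C(C)(C)C)c(OC)c3 | intermediate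
7 | 4-[(2R)-6-bromo-8-methoxy-4-oxochroman-2-yl]-2,6-dimethoxyphenyl pivalate | COc1cc(Br)cc2C(=O)C[C@@H](Oc12)c3cc(OC)c(OC(=O)C(C)(C)C)c(OC)c3 | intermediate
8 | 4-[(2R)-6-bromo-4,8-dimethoxy-2H-chromen-2-yl]-2,6-dimethoxyphenyl pivalate | COc1cc(Br)cc2C(OC)=C[C@@H](Oc12)c3cc(OC)c(OC(=O)C(C)(C)C)c(OC)c3 | intermediate (not isolated)
9 | methyl (2R,3R)-5-bromo-2-[3,5-dimethoxy-4-(pivaloyloxy)phenyl]-7-methoxy-2,3-dihydro-1-benzofuran-3-carboxylate | COc1cc(cc(OC)c1OC(=O)C(C)(C)C)[C@@H]1Oc2c(OC)cc(Br)cc2[C@H]1C(=O)OC | intermediate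
10 | 4-[(2R,3S)-5-bromo-3-(hydroxymethyl)-7-methoxy-2,3-dihydro-1-benzofuran-2-yl]-2,6-dimethoxyphenol | COc1cc(cc(OC)c1O)[C@@H]1Oc2c(OC)cc(Br)cc2[C@H]1CO | intermediate
11 | (S)-4-benzyl-1,3-oxazolidin-2-one | O=C1N[C@@H](Cc2ccccc2)CO1 | starting material
12 | bromoacetyl bromide | BrCC(Br)=O | starting material
13 | (4S)-4-benzyl-3-(bromoacetyl)-1,3-oxazolidin-2-one | O=C1OC[C@H](Cc2ccccc2)N1C(=O)CBr | intermediate
14 | (4S)-4-benzyl-3-[(4-Q-2,6-dimethoxyphenoxy)acetyl]-1,3-oxazolidin-2-one | COc1cc(cc(OC)c1OCC(=O)N3C(=O)OC[C@@H]3Cc4ccccc4)[C@@H]5Oc6c(OC)cc(Br)cc6[C@H]5CO | intermediate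
15 | bis-TMS ether of 16 (on the new benzylic OH and on the CH2OH of Q) | CC(C)(C)C(=O)Oc1c(OC)cc(cc1OC)[C@@H](O[Si](C)(C)C)[C@H](C(=O)N3C(=O)OC[C@@H]3Cc4ccccc4)Oc5c(OC)cc(cc5OC)[C@@H]6Oc7c(OC)cc(Br)cc7[C@H]6CO[Si](C)(C)C | intermediate (not isolated)
16 | (4S)-4-benzyl-3-[(2R,3R)-3-hydroxy-3-(3,5-dimethoxy-4-pivaloyloxyphenyl)-2-(4-Q-2,6-dimethoxyphenoxy)propanoyl]-1,3-oxazolidin-2-one | CC(C)(C)C(=O)Oc1c(OC)cc(cc1OC)[C@@H](O)[C@H](C(=O)N3C(=O)OC[C@@H]3Cc4ccccc4)Oc5c(OC)cc(cc5OC)[C@@H]6Oc7c(OC)cc(Br)cc7[C@H]6CO | intermediate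
17 | (1R,2S)-1-(4-hydroxy-3,5-dimethoxyphenyl)-2-(4-Q-2,6-dimethoxyphenoxy)propane-1,3-diol | COc1cc(cc(OC)c1O)[C@@H](O)[C@H](CO)Oc5c(OC)cc(cc5OC)[C@@H]6Oc7c(OC)cc(Br)cc7[C@H]6CO | intermediate
18 | (4S)-4-benzyl-3-[(4-{(1R,2S)-1,3-dihydroxy-2-(4-Q-2,6-dimethoxyphenoxy)propyl}-2,6-dimethoxyphenoxy)acetyl]-1,3-oxazolidin-2-one | COc1cc(cc(OC)c1OCC(=O)N3C(=O)OC[C@@H]3Cc4ccccc4)[C@@H](O)[C@H](CO)Oc5c(OC)cc(cc5OC)[C@@H]6Oc7c(OC)cc(Br)cc7[C@H]6CO | intermediate
19 | vanillin acetate (4-formyl-2-methoxyphenyl acetate) | CC(=O)Oc1ccc(C=O)cc1OC | starting material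
20 | tetrakis-TMS ether of 21 (all four aliphatic OH groups silylated) | CC(=O)Oc1ccc(cc1OC)[C@@H](O[Si](C)(C)C)[C@H](C(=O)N3C(=O)OC[C@@H]3Cc4ccccc4)Oc8c(OC)cc(cc8OC)[C@@H](O[Si](C)(C)C)[C@H](CO[Si](C)(C)C)Oc5c(OC)cc(cc5OC)[C@@H]6Oc7c(OC)cc(Br)cc7[C@H]6CO[Si](C)(C)C | intermediate (not isolated)
21 | (4S)-4-benzyl-3-[(2R,3R)-3-(4-acetoxy-3-methoxyphenyl)-3-hydroxy-2-(4-{(1R,2S)-1,3-dihydroxy-2-(4-Q-2,6-dimethoxyphenoxy)propyl}-2,6-dimethoxyphenoxy)propanoyl]-1,3-oxazolidin-2-one | CC(=O)Oc1ccc(cc1OC)[C@@H](O)[C@H](C(=O)N3C(=O)OC[C@@H]3Cc4ccccc4)Oc8c(OC)cc(cc8OC)[C@@H](O)[C@H](CO)Oc5c(OC)cc(cc5OC)[C@@H]6Oc7c(OC)cc(Br)cc7[C@H]6CO | intermediate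
22 | (1R,2S)-1-(4-hydroxy-3-methoxyphenyl)-2-(4-{(1R,2S)-1,3-dihydroxy-2-(4-Q-2,6-dimethoxyphenoxy)propyl}-2,6-dimethoxyphenoxy)propane-1,3-diol | COc1cc(ccc1O)[C@@H](O)[C@H](CO)Oc8c(OC)cc(cc8OC)[C@@H](O)[C@H](CO)Oc5c(OC)cc(cc5OC)[C@@H]6Oc7c(OC)cc(Br)cc7[C@H]6CO | intermediate
23 | (E)-2-(3,3-diethoxyprop-1-en-1-yl)-4,4,5,5-tetramethyl-1,3,2-dioxaborolane | CCOC(OCC)/C=C/B1OC(C)(C)C(C)(C)O1 | starting material
24 | diethyl acetal of the target (22 with Br replaced by (E)-3,3-diethoxyprop-1-enyl) | COc1cc(ccc1O)[C@@H](O)[C@H](CO)Oc8c(OC)cc(cc8OC)[C@@H](O)[C@H](CO)Oc5c(OC)cc(cc5OC)[C@@H]6Oc7c(OC)cc(/C=C/C(OCC)OCC)cc7[C@H]6CO | intermediate (not isolated)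
25 | CNP0192639.1, (E)-3-{(2R,3S)-2-[4-({(1R,2S)-1-[4-({(1R,2S)-1,3-dihydroxy-1-(4-hydroxy-3-methoxyphenyl)propan-2-yl}oxy)-3,5-dimethoxyphenyl]-1,3-dihydroxypropan-2-yl}oxy)-3,5-dimethoxyphenyl]-3-(hydroxymethyl)-7-methoxy-2,3-dihydro-1-benzofuran-5-yl}prop-2-enal | COc1cc([C@@H](O)[C@H](CO)Oc2c(OC)cc([C@@H](O)[C@H](CO)Oc3c(OC)cc([C@@H]4Oc5c(OC)cc(/C=C/C=O)cc5[C@H]4CO)cc3OC)cc2OC)ccc1O | target

**Step count**
Total: 14 steps. Longest linear sequence: 12 steps (1 → 2 → 6 → 7 → 9 → 10 → 14 → 16 → 17 → 18 → 21 → 22 → 25).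

**Three steps most likely to fail, with fallbacks**

Step 5 (key ring contraction). The migrating ring-D carbon carries two meta substituents (Br, OMe) that slow the shift, so 2→3 migration of ring C (isoflavone), flavone formation or simple 3-methoxylation may compete, and the oxidant meets three electron-rich rings. Fallback, from 7 back to 9: brominate 7 with CuBr2 (EtOAc/CHCl3, reflux) to the trans-3-bromoflavanone F1 (equatorial bromine). Convert it with HC(OMe)3/MeOH/TsOH into the α-bromo dimethyl ketal F2. Then promote the 1,2-aryl shift with ZnBr2 in toluene at 90 °C (Lewis-acid rearrangement of an α-halo ketal, as in the 2-arylpropionate process), which proceeds with inversion at C3 and gives 9 directly. This separates halogenation from migration and keeps any oxidant away from the arenes.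

Step 9 (first anti-aldol; step 12 repeats the reaction on a more hydroxylated substrate). The magnesium-catalysed anti-aldol is established for propionyl-type imides, and a bulky aryloxyacetyl imide may give lower anti selectivity or react sluggishly. Fallback, from 10 back to 17: alkylate phenol 10 with bromoacetaldehyde diethyl acetal (Cs2CO3, DMF, 100 °C) to the aryloxy acetal F3 and hydrolyse it (aq TFA, THF) to the aryloxyacetaldehyde F4. A D-proline-catalysed enamine cross-aldol with aldehyde 4 (DMF, 4 °C), which is anti-selective through the usual hydrogen-bonded chair transition state, gives the (2R,3R)-β-hydroxy aldehyde F5. LiBH4 then reduces the aldehyde and removes the pivalate to give 17.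

Step 4 (kinetic resolution). Yield is capped at 50% and the selectivity factor for this 6-bromo-8-methoxy flavanone is not known. Fallback, from 2 (with 4) back to 7: C-acylate the dianion of 2 (LiHMDS, then Boc2O) to the β-keto ester F6 and condense it with 4 (piperidine/AcOH, toluene, Dean–Stark) to the alkylidene β-keto ester F7. A cinchona-alkaloid thiourea (the pseudoenantiomer that gives the 2R series, 10 mol %, toluene, −25 °C) catalyses the enantioselective intramolecular oxa-Michael addition to the flavanone-3-carboxylate F8. F8 is decarboxylated in the same flask (TsOH, 80 °C) to 7, so the stereocentre is made catalytically and not by discarding half the material.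

**Further compounds**
F1 | step 5 | 4-[(2S,3S)-3,6-dibromo-8-methoxy-4-oxochroman-2-yl]-2,6-dimethoxyphenyl pivalate (2,3-trans) | COc1cc(Br)cc2C(=O)[C@@H](Br)[C@@H](Oc12)c3cc(OC)c(OC(=O)C(C)(C)C)c(OC)c3
F2 | step 5 | 4-[(2S,3S)-3,6-dibromo-4,4,8-trimethoxychroman-2-yl]-2,6-dimethoxyphenyl pivalate | COc1cc(Br)cc2C(OC)(OC)[C@@H](Br)[C@@H](Oc12)c3cc(OC)c(OC(=O)C(C)(C)C)c(OC)c3
F3 | step 9 | {(2R,3S)-5-bromo-2-[4-(2,2-diethoxyethoxy)-3,5-dimethoxyphenyl]-7-methoxy-2,3-dihydro-1-benzofuran-3-yl}methanol | CCOC(COc1c(OC)cc(cc1OC)[C@@H]3Oc4c(OC)cc(Br)cc4[C@H]3CO)OCC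
F4 | step 9 | (4-Q-2,6-dimethoxyphenoxy)acetaldehyde | O=CCOc1c(OC)cc(cc1OC)[C@@H]3Oc4c(OC)cc(Br)cc4[C@H]3CO
F5 | step 9 | 4-[(1R,2R)-1-hydroxy-3-oxo-2-(4-Q-2,6-dimethoxyphenoxy)propyl]-2,6-dimethoxyphenyl pivalate | CC(C)(C)C(=O)Oc1c(OC)cc(cc1OC)[C@@H](O)[C@H](C=O)Oc5c(OC)cc(cc5OC)[C@@H]6Oc7c(OC)cc(Br)cc7[C@H]6CO
F6 | step 4 | tert-butyl 3-(5-bromo-2-hydroxy-3-methoxyphenyl)-3-oxopropanoate | COc1cc(Br)cc(C(=O)CC(=O)OC(C)(C)C)c1O
F7 | step 4 | tert-butyl 2-(5-bromo-2-hydroxy-3-methoxybenzoyl)-3-[3,5-dimethoxy-4-(pivaloyloxy)phenyl]prop-2-enoate (E/Z mixture) | COc1cc(Br)cc(C(=O)C(=Cc2cc(OC)c(OC(=O)C(C)(C)C)c(OC)c2)C(=O)OC(C)(C)C)c1O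
F8 | step 4 | tert-butyl (2R)-6-bromo-2-[3,5-dimethoxy-4-(pivaloyloxy)phenyl]-8-methoxy-4-oxochroman-3-carboxylate (C3 labile, keto/enol mixture) | COc1cc(Br)cc2C(=O)C(C(=O)OC(C)(C)C)[C@@H](Oc12)c3cc(OC)c(OC(=O)C(C)(C)C)c(OC)c3
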